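The pitfall at this bench is to see a slow slurry and reach for a rate.

solid substrate 0.82 M; partner 1.20 equiv; time 10 d

1. the target and solid product together standing at 10 d, as a percentage of the solid substrate charged
2. the change that raises the amount of target and solid product together at 10 d, in percent of the solid substrate charged most ("none" if none brings more than 2 percentage points) (east / north / south-east / north-east / none)
3. amount of target and solid product together at 10 d, in percent of the solid substrate charged, after south-east

- east: doubling the dissolution coefficient of step 3, all else as stated
- north: doubling the amount of partner, all else as stated
- south-east: doubling the solubility in step 2, all else as stated
- north-east: doubling the dissolution coefficient of step 2, all else as stated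

- what is said of target includes solid product
- solid substrate, solid product is a solid; its amount is given per volume of the solution
- at the start none of the solid substrate is in solution
- run time (flask): 10 d

    dissolved substrate + partner → target (k1 = 3.1 M⁻¹ h⁻¹)
    solid product ⇌ target, rate k2*(cs2 - [target]) while solid is left; crystals form when [target] > cs2 (cs2 = 0.057 M, k2 = 17 h⁻¹)
    solid substrate ⇌ dissolved substrate, rate k3*(cs3 - [dissolved substrate]) while solid is left; crystals form when [dissolved substrate] > cs3 (cs3 = 0.23 M, k3 = 0.12 h⁻¹)
    target ⇌ isomer of the product (K4 = 0.53, k4 = 0.020 h⁻¹)
    partner → decomposed reagent (k5 = 0.0059 h⁻¹)

Now in the flask: solid substrate creeps into solution and meets partner there, while partner decays with a half-life of 4.9 d. The target formed crystallises above its solubility of 0.057 M, and dissolved target turns reversibly into isomer, with equilibrium constant 0.53.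

By my reckoning, the solid needs at least 1.24 d to dissolve, less than the partner half-life, and partner is charged in excess, so I take conversion as complete without proving it.

Then count turnovers. The target and isomer pair relaxes with a half-life of 0.500 d, so the run holds 20.0 of them. The charge of 0.82 M far exceeds the solubility, so crystals should stand at the end and hold dissolved target at its solubility. Isomer then settles at the equilibrium constant times that solubility. As a share of the charge this is the isomer toll, 3.68 %.

On arrival, expect 96.3 % as target and solid product. Leave the solubility alone: doubling it doubles the toll and gives 92.6 %. The toll contains no dissolution coefficient and no partner charge.

The forecast gives 96.3 %, none and 92.6 %, holding that “East, north and north-east change only rates, so they gain nothing”.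

The simulation gives 96.3 %, none and 92.6 %. At 10.0 d the flask holds isomer at 3.68 % against the toll of 3.68 %, beside solid product at 89.4 %.

The neighbour flask, charged with 0.480 equiv of partner, has the same solubility, equilibrium constant and charge of solid substrate, so the same toll of 3.68 % is reckoned for it while crystals stand. Its solid product ends at 34.7 %, and its isomer stands at 3.68 %. Partner is the limiting reagent of the neighbour flask, with 0 % left, and solid substrate remains there at 26.6 % with dissolved substrate at 28.0 %. Target and solid product together end the neighbour flask at 41.6 %.

The constants used here were drawn at random within sensible limits, and the outcome is calculated.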